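## The problem

3,5,6,7,8-Pentamethoxyflavone (10) is a 2-phenylchromen-4-one. Ring A (C4a, C5–C8, C8a) is fused to the pyranone ring C through the C4a–C8a bond, carries a methoxy group on each of C5–C8, and C3 of ring C carries a fifth. The molecule has no stereocentre, so the difficulty is one of regiochemistry and oxidation pattern. All six carbons of ring A are substituted, five of them by oxygen (C5, C6, C7, C8, and C8a through O1), and simple benzene building blocks offer at most four contiguous oxygens. A classical flavone closure uses a phenol ortho to the acyl group as the future O1. Starting from a tetraoxygenated benzene this would spend one of the four oxygens and leave C5 bare, so the fifth C–O bond has to be made at a ring C–H carbon. The 3-methoxy group is best brought in together with C3, because late oxygenation of C3 costs steps. The sensitive points are: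
- the methoxy group ortho to the carbonyl, which strong Lewis acids cleave through chelation;
- the 2-methoxy-1,3-diketone of any open-chain precursor, which is open to retro-Claisen cleavage by alkoxide and to oxidation at its methine;
- the quinone and hydroquinone levels of ring A, which are sensitive to base and air.

The enabling feature is that the oxygens on C5 and C8 are para to each other and flank the C6/C7 dimethoxy pair. Ring A is therefore the reduced, methylated form of a 2,3-dimethoxy-1,4-benzoquinone in which C4a bears the acyl group and C8a is the single unsubstituted carbon, the β-position of both the C5 quinone carbonyl and the C4 ketone.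

## Retrosynthesis

**O5–CH3 and O8–CH3 (10 to 8 to 9).** The first cut removes the methyl groups from O5 and O8 of 10. This exposes hydroquinone 8 and, two electrons higher, flavone-5,8-quinone 9. This pair is chosen over any other pair of methoxy groups because only the para pair maps ring A onto a p-quinone, the level at which C8a becomes electrophilic. The skeleton is not simplified. The forward direction needs a dithionite reduction and a double O-methylation that includes the hydrogen-bonded 5-hydroxyl, both routine.

**O1–C8a (9 to 7).** In 9 the ring oxygen sits on C8a, the quinone carbon next to the acyl-bearing C4a. Cutting O1–C8a and returning two hydrogens gives acylquinone 7, in which C8a carries hydrogen. The neighbouring cuts are worse. Cutting O1–C2 would call for a hydroxyl on C8a and hence a pentaoxygenated benzene. Cutting C4–C4a would call for acylation of a fully substituted ring. Precursor 7 has one ring fewer and only four oxygens on the carbocycle. The forward reaction must make the enol oxygen of the diketone add to C8a, and must reoxidise the hydroquinone 8 that forms first. At the hydroquinone level, uncyclised material could lose water through the C5 oxygen and give an isomeric flavone without the C5 oxygen.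

**Quinone oxygens back to methyl ethers (7 to 6).** The two quinone carbonyls of 7 are returned to methoxy groups, which gives tetramethoxyaryl diketone 6. This is the retron of an oxidative demethylation. In 6 the C5 and C8 methoxy groups are the only para pair, so the substitution pattern fixes where the quinone forms. Methyl ethers are preferred to free phenols here because a free C5 hydroxyl beside the diketone would cyclise in the wrong sense. The forward oxidant must take the electron-rich arene and leave the diketone methine alone.

**C2–C3 (6 to 4 and 5).** The diketone is cut between the methoxy-bearing C3 and the benzoyl carbon C2. This gives aryl methoxymethyl ketone 4 and methyl benzoate 5, a commercial, non-enolisable ester. The forward step is a crossed Claisen condensation in which only 4 can form an enolate. The 3-methoxy group of the target is already in place, so no later oxidation at C3 is needed.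

**C4–C4a (4 to 1 and 2, through 3).** The aryl–carbonyl bond is cut to 1,2,3,4-tetramethoxybenzene 1 and the Weinreb amide 2 of methoxyacetic acid. The two ring hydrogens of 1 are equivalent and each is ortho to a methoxy group, so directed lithiation gives a single aryllithium 3, and 2 stops cleanly at the ketone. A Lewis-acid acylation with the corresponding acid chloride would form the same bond. It is avoided because it exposes the ortho methoxy group to chelation-assisted cleavage and the α-alkoxy acylium ion to loss of carbon monoxide.

## Roads not taken

**Alternative 1:** The cut goes through ring A itself. Breaking C4a–C8a and O1–C2 unfolds the flavone into the open-chain methyl 2,3,3,4,8-pentamethoxy-5,7,9-trioxo-9-phenylnonanoate A2, whose backbone carbons are C8a to C2 of the flavone and whose C7 is a dimethyl ketal.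
- Forward step: base would make the C4a methylene, which lies between two ketones, attack the ester carbon in a Claisen closure of ring A. Acid would then aromatise the ring by loss of methanol from C7 and close ring C by attack of the new C8a hydroxyl on the C2 ketone. The product is 5-hydroxy-3,6,7,8-tetramethoxyflavone A1, one methylation away from 10.
- Merits: two rings form in one operation, every oxygen is present at the right level from the start, ring A needs no redox chemistry, and the end game is one step shorter than in the chosen plan.
- Weak points: A2 carries nine functionalised carbons, three stereocentres that are thrown away, and a ketal flanked by two methoxy methines. It has several acidic sites, so aldol closures, pyranone formation through oxygen, β-elimination of methoxide and retro-Claisen cleavage all compete with the intended fold. No short access to A2 is apparent, and making it would cost more steps than the whole chosen route.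
- Comparison: alternative 1 is the better plan in bond-forming economy at the key step and in its end game. The chosen plan sets against this that ring A with four of its oxygens is bought as 1 and the whole line is six steps.

**Alternative 2:** Ring C is cut at C4a–C4, C4–C3 and O1–C2 into three components: 2-iodo-3,4,5,6-tetramethoxyphenol A4, carbon monoxide A6 and phenylacetylene A5.
- Forward step: a carbonylative Sonogashira coupling (PdCl2(PPh3)2, CuI, amine) gives an o-hydroxyaryl ynone, which closes by attack of the phenol on the alkyne to 5,6,7,8-tetramethoxyflavone A3.
- Merits: this is an established reaction class for flavones and is highly convergent. Its key step is better precedented than that of the chosen plan, and it avoids quinones altogether.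
- Weak points: A3 lacks the C3 oxygen, so C3–H must be oxidised and the new hydroxyl methylated, two further steps. A4 is not a stock compound; from 1 it needs an oxygen and an iodine on the two remaining ring carbons, about three steps. Its iodide is flanked on both sides and sits on a very electron-rich ring, so oxidative addition to zerovalent palladium is slow and the non-carbonylative coupling competes. The ynone may also close in the five-membered (aurone) sense.
- Comparison: the overall length is about the same as the chosen route or slightly longer. The chosen plan sets against the better precedent that the 3-methoxy group is built in from 2, that the fifth ring-A oxygen is created by the ring closure itself and not by a separate C–H oxygenation, and that no palladium or pressurised A6 is needed.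

**Alternative 3:** Ring A is cut at C4a–C5 and C8–C8a, so that it is built from a four-carbon squarate unit on a preformed pyranone.
- Forward step: dimethyl squarate A9 would be combined with 3-methoxy-2-phenyl-4H-pyran-4-one A10, metalated at C6, to give 4-hydroxy-2,3-dimethoxy-4-(5-methoxy-4-oxo-6-phenyl-4H-pyran-2-yl)cyclobut-2-en-1-one A8. Heating opens the cyclobutenone to a vinylketene, which closes by 6π electrocyclisation onto pyranone C5 and tautomerises to 5,8-dihydroxy-3,6,7-trimethoxyflavone A7, the same compound as 8.
- Merits: the route is convergent, and ring A arrives at the hydroquinone level with its regiochemistry fixed by construction and without any oxidant. It joins the chosen route at 8, so it avoids the oxidation and reduction of steps 3 to 5. In that respect it is the better plan.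
- Weak points: A10 must itself be made in several steps. Its metalation at C6 competes with addition to the pyranone carbonyl and with deprotonation at C5, and is not secured. The electrocyclisation has to engage the C5=C6 bond of an electron-poor pyranone rather than an arene.
- Comparison: the chosen plan sets against the cleaner redox economy that all three of its building blocks (1, 2, 5) are commercial and that the steps before the key step are well precedented.

Key step: step 4

Assumption: diketones 6 and 7 are written as racemic keto forms. They equilibrate with their enols, and their methine stereocentre has no bearing on the achiral target.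

## Route

Step 1
Reactants: 1 1,2,3,4-tetramethoxybenzene; 2 N,2-dimethoxy-N-methylacetamide
Product: 4 2-methoxy-1-(2,3,4,5-tetramethoxyphenyl)ethan-1-one, via 2,3,4,5-tetramethoxyphenyllithium 3 (not isolated)
Conditions: n-BuLi, TMEDA, THF, 0 °C to rt; then 2, −78 to 0 °C; aq. HCl
Reagents that add atoms: none
Why: Directed ortho-lithiation followed by Weinreb ketone synthesis; the two ring hydrogens of 1 are equivalent and each lies ortho to a methoxy group, the chelated tetrahedral adduct stops at the ketone, and no Lewis acid touches the methoxy groups.

Step 2
Reactants: 4 2-methoxy-1-(2,3,4,5-tetramethoxyphenyl)ethan-1-one; 5 methyl benzoate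
Product: 6 2-methoxy-1-phenyl-3-(2,3,4,5-tetramethoxyphenyl)propane-1,3-dione (racemic keto form)
Conditions: NaH, THF, reflux; then aq. HCl, 0 °C
Reagents that add atoms: none
Why: Crossed Claisen condensation of a ketone enolate with a non-enolisable ester; hydrogen evolution and formation of the diketonate drive it, and the diketonate shields the product from retro-Claisen cleavage until the acidic quench.

Step 3
Reactants: 6 2-methoxy-1-phenyl-3-(2,3,4,5-tetramethoxyphenyl)propane-1,3-dione
Product: 7 2,3-dimethoxy-5-(2-methoxy-3-oxo-3-phenylpropanoyl)cyclohexa-2,5-diene-1,4-dione (racemic keto form)
Conditions: (NH4)2Ce(NO3)6, MeCN/H2O, 0 °C, short contact time; extractive work-up, used crude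
Reagents that add atoms: water, O
Why: Oxidative demethylation of a para-dimethoxyarene by single-electron oxidation with tetravalent cerium; the C5 and C8 methoxy groups are the only para pair, the pattern that turns 1,2,3,4-tetramethoxyarenes into 2,3-dimethoxy-1,4-benzoquinones, and the mostly diketo side chain should be a poorer electron donor than the arene.

Step 4
Reactants: 7 2,3-dimethoxy-5-(2-methoxy-3-oxo-3-phenylpropanoyl)cyclohexa-2,5-diene-1,4-dione
Product: 9 3,6,7-trimethoxy-2-phenyl-4H-chromene-4,5,8-trione (3,6,7-trimethoxyflavone-5,8-quinone), via 5,8-dihydroxy-3,6,7-trimethoxyflavone 8 (not isolated)
Conditions: Ag2O, MgSO4, CH2Cl2, rt, dark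
Reagents that add atoms: none
Why: Proposed new method: the diketone of 7 enolises towards the benzoyl carbon on the basic Ag2O surface, and that enol oxygen adds to C8a, the one unsubstituted quinone carbon and the β-carbon of both the C5 quinone carbonyl and the C4 ketone, to form the O1–C8a bond. Loss of the C8a hydrogen then aromatises ring A to hydroquinone 8, which Ag2O (monovalent silver, reduced to the metal) dehydrogenates to 9; the same oxidant returns any hydroquinone of 7 formed by redox exchange to 7, so no material stays at the level where dehydrative closure through the C5 oxygen is possible. The closest known reaction types are the conjugate addition of heteroatom and carbon nucleophiles to 2-acyl-1,4-benzoquinones at the carbon next to the acyl group, the oxidative coupling of hydroquinones with 1,3-dicarbonyl compounds to benzofurans, and the base-mediated closure of 1-(2-halophenyl)-1,3-diketones to flavones, in which the same enolate oxygen attacks the same ring carbon. Ring C closes in the 6-endo-trig mode, because the attacked C4a=C8a double bond lies inside the new ring. No stereocentre is formed and the methine stereocentre of 7 disappears. The selectivity needed is oxygen attack at C8a: carbon C3 could reach C8a only through a four-membered ring, addition of the enol oxygen to the C5 carbonyl gives a hemiketal that can revert, and C6 and C7 are out of reach, whereas attack at C8a is made irreversible by aromatisation. Coordination of silver or a proton between O4 and O5 should hold the C4 carbonyl syn to C5, the geometry of the flavone, and make C8a more electrophilic.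

Step 5
Reactants: 9 3,6,7-trimethoxy-2-phenyl-4H-chromene-4,5,8-trione
Product: 8 5,8-dihydroxy-3,6,7-trimethoxyflavone
Conditions: Na2S2O4, EtOAc/H2O, rt, argon
Reagents that add atoms: none
Why: Two-electron reduction of a quinone to its hydroquinone with dithionite; the pyranone and the methoxy groups are inert to it, and work-up under argon should keep the product from reverting to 9.

Step 6
Reactants: 8 5,8-dihydroxy-3,6,7-trimethoxyflavone
Product: 10 3,5,6,7,8-pentamethoxyflavone
Conditions: Me2SO4, K2CO3, acetone, reflux, argon
Reagents that add atoms: dimethyl sulfate, COS(=O)(=O)OC
Why: Williamson O-methylation of both phenols; excess reagent at reflux is the standard way to methylate the hydrogen-bonded 5-hydroxyl of flavones, and exclusion of air protects the hydroquinone until it is capped.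

## Compound list

1 | 1,2,3,4-tetramethoxybenzene | COc1ccc(OC)c(OC)c1OC | starting material
2 | N,2-dimethoxy-N-methylacetamide | COCC(=O)N(C)OC | starting material
3 | 2,3,4,5-tetramethoxyphenyllithium | [Li]c1cc(OC)c(OC)c(OC)c1OC | intermediate
4 | 2-methoxy-1-(2,3,4,5-tetramethoxyphenyl)ethan-1-one | COCC(=O)c1cc(OC)c(OC)c(OC)c1OC | intermediate
5 | methyl benzoate | COC(=O)c1ccccc1 | starting material
6 | 2-methoxy-1-phenyl-3-(2,3,4,5-tetramethoxyphenyl)propane-1,3-dione (racemic keto form) | COC(C(=O)c1ccccc1)C(=O)c1cc(OC)c(OC)c(OC)c1OC | intermediate
7 | 2,3-dimethoxy-5-(2-methoxy-3-oxo-3-phenylpropanoyl)cyclohexa-2,5-diene-1,4-dione (racemic keto form) | COC(C(=O)c1ccccc1)C(=O)C1=CC(=O)C(OC)=C(OC)C1=O | intermediate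
8 | 5,8-dihydroxy-3,6,7-trimethoxyflavone | COc1c(-c2ccccc2)oc2c(O)c(OC)c(OC)c(O)c2c1=O | intermediate
9 | 3,6,7-trimethoxy-2-phenyl-4H-chromene-4,5,8-trione | COC1=C(c2ccccc2)OC2=C(C1=O)C(=O)C(OC)=C(OC)C2=O | intermediate
10 | 3,5,6,7,8-pentamethoxyflavone | COc1c(OC)c(OC)c2c(=O)c(OC)c(-c3ccccc3)oc2c1OC | target

Total step count: 6. Longest linear sequence: 6 steps, from 1 to 10.

## Least certain steps

**Step 4 (key step, proposed new method).** The most likely failure is that intermolecular reactions outrun the intramolecular oxygen attack. A diketonate carbon of one molecule can add to the quinone of another, and the weakly enolised 2-methoxy diketone may be slow to reach the conformation that brings its oxygen over C8a. Base-induced loss of the vinylogous-ester methoxy groups of the quinone is a second drain.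

The fallback uses known chemistry only. It sets out from 4 and returns to the route at 10.
- Ketone 4 is brominated at its single ring C–H (NBS, MeCN, rt) to 1-(2-bromo-3,4,5,6-tetramethoxyphenyl)-2-methoxyethan-1-one F1.
- The Claisen condensation of step 2 (NaH, 5, THF) then gives 1-(2-bromo-3,4,5,6-tetramethoxyphenyl)-2-methoxy-3-phenylpropane-1,3-dione F2.
- Intramolecular Ullmann-type O-arylation (CuI, 1,10-phenanthroline, K2CO3, DMF, 110 °C), an established flavone closure of 1-(2-haloaryl)-1,3-diketones, joins O1 to C8a and gives 10 directly.

This detour is shorter than the main line and gives up the quinone idea altogether. It is held in reserve because the main line forms the C8a–O1 bond without a halogen handle and delivers 8 and 9, in which O5 and O8 are set apart from the other oxygens.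

**Step 3.** The likely failure is oxidation at the diketone methine (single-electron oxidation of the enol by tetravalent cerium) or formation of ortho-quinones in competition with the para demethylation. Premature ring closure in the acidic medium would do no harm, since it leads to 9.

The fallback carries the side chain through the ring oxidation at the aldol level, where there is no enol to oxidise. It sets out from 4 and returns at 7, and it also bypasses the Claisen condensation.
- Aldol addition of the lithium enolate of 4 (LiN(i-Pr)2, THF, −78 °C) to benzaldehyde gives 3-hydroxy-2-methoxy-3-phenyl-1-(2,3,4,5-tetramethoxyphenyl)propan-1-one F3 as a diastereomer mixture.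
- (NH4)2Ce(NO3)6 in MeCN/H2O at 0 °C converts the ring into the quinone 5-(3-hydroxy-2-methoxy-3-phenylpropanoyl)-2,3-dimethoxycyclohexa-2,5-diene-1,4-dione F4.
- Dess–Martin periodinane in CH2Cl2 oxidises the secondary alcohol to the diketone 7.

**Step 2.** The likely failure is self-condensation of the hindered, electron-rich aryl ketone enolate and methoxide-induced retro-Claisen cleavage, both outpacing productive acylation.

The fallback forms the other C–C bond of the diketone with the roles of the partners exchanged. It sets out from 1 (through 3) and returns at 6.
- Aryllithium 3 is added to excess methyl chloroformate at −78 °C to give methyl 2,3,4,5-tetramethoxybenzoate F5.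
- F5 is condensed with the unhindered enolate of commercial 2-methoxy-1-phenylethan-1-one (NaH, THF, reflux) to give 6.

**Step 6.** The likely failure is air oxidation of the hydroquinone dianion back to the quinone under the basic conditions before both oxygens are capped, with methylation stalling at the chelated 5-hydroxyl.

The fallback stores the hydroquinone as a stable diester and releases it only in the presence of the alkylating agent. It sets out from 9 and returns at 10.
- Reductive acetylation (Zn, Ac2O, NaOAc) gives 3,6,7-trimethoxy-4-oxo-2-phenyl-4H-chromene-5,8-diyl diacetate F6.
- Deacetylative methylation (Me2SO4, K2CO3, MeOH/acetone, reflux, argon) cleaves the acetates and methylates the phenoxides as they appear, giving 10.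

## Further compounds

F1 | step 4 | 1-(2-bromo-3,4,5,6-tetramethoxyphenyl)-2-methoxyethan-1-one | COCC(=O)c1c(Br)c(OC)c(OC)c(OC)c1OC
F2 | step 4 | 1-(2-bromo-3,4,5,6-tetramethoxyphenyl)-2-methoxy-3-phenylpropane-1,3-dione (racemic keto form) | COC(C(=O)c1ccccc1)C(=O)c1c(Br)c(OC)c(OC)c(OC)c1OC
F3 | step 3 | 3-hydroxy-2-methoxy-3-phenyl-1-(2,3,4,5-tetramethoxyphenyl)propan-1-one (diastereomer mixture, racemic) | COC(C(O)c1ccccc1)C(=O)c1cc(OC)c(OC)c(OC)c1OC
F4 | step 3 | 5-(3-hydroxy-2-methoxy-3-phenylpropanoyl)-2,3-dimethoxycyclohexa-2,5-diene-1,4-dione (diastereomer mixture, racemic) | COC(C(O)c1ccccc1)C(=O)C1=CC(=O)C(OC)=C(OC)C1=O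
F5 | step 2 | methyl 2,3,4,5-tetramethoxybenzoate | COC(=O)c1cc(OC)c(OC)c(OC)c1OC
F6 | step 6 | 3,6,7-trimethoxy-4-oxo-2-phenyl-4H-chromene-5,8-diyl diacetate | COc1c(-c2ccccc2)oc2c(OC(C)=O)c(OC)c(OC)c(OC(C)=O)c2c1=O
A1 | alternative 1 | 5-hydroxy-3,6,7,8-tetramethoxyflavone | COc1c(OC)c(O)c2c(=O)c(OC)c(-c3ccccc3)oc2c1OC
A2 | alternative 1 | methyl 2,3,3,4,8-pentamethoxy-5,7,9-trioxo-9-phenylnonanoate (stereoisomer mixture) | COC(=O)C(OC)C(OC)(OC)C(OC)C(=O)CC(=O)C(OC)C(=O)c1ccccc1
A3 | alternative 2 | 5,6,7,8-tetramethoxyflavone | COc1c(OC)c(OC)c2c(=O)cc(-c3ccccc3)oc2c1OC
A4 | alternative 2 | 2-iodo-3,4,5,6-tetramethoxyphenol | COc1c(O)c(I)c(OC)c(OC)c1OC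
A5 | alternative 2 | phenylacetylene | C#Cc1ccccc1
A6 | alternative 2 | carbon monoxide | [C-]#[O+]
A7 | alternative 3 | 5,8-dihydroxy-3,6,7-trimethoxyflavone (identical with 8) | COc1c(OC)c(O)c2c(=O)c(OC)c(-c3ccccc3)oc2c1O
A8 | alternative 3 | 4-hydroxy-2,3-dimethoxy-4-(5-methoxy-4-oxo-6-phenyl-4H-pyran-2-yl)cyclobut-2-en-1-one (racemic) | COC1=C(OC)C(O)(c2cc(=O)c(OC)c(-c3ccccc3)o2)C1=O
A9 | alternative 3 | dimethyl squarate | COC1=C(OC)C(=O)C1=O
A10 | alternative 3 | 3-methoxy-2-phenyl-4H-pyran-4-one | COc1c(-c2ccccc2)occc1=O
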